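**Plan**

- Ring A is the ring with the methylidene, OH, Br and CMe2 groups; ring B is the ring with Br, Cl and CH3. In ring A the CHBr carbon, the CMe2 carbon, the spiro carbon and the C(=CH2) carbon lie in a row, which is the imprint of a bromonium-opened cation–olefin closure onto an exocyclic tetrasubstituted alkene of ring B. The retrosynthesis therefore cuts the CMe2–spiro bond last.
- Further cuts: the ring-B C–Br/C–Cl pair (back to an alkene via an epoxide), the ring-B alkene (metathesis), the allyl–alkene bond (Stille), the tetrasubstituted alkene (enol triflate of an α-acyl lactone), the acyl–lactone bond, and the lactone C–C bond to an α-bromo aldehyde made from prenol.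
- Forward: the halogenated side chain is made first as a γ-lactone, which is then acylated and converted to the Z enol triflate. Allylation and metathesis close ring B, which is then taken through epoxide and bromohydrin to the trans bromochloride. The lactone is reduced and the allylic alcohol turned into an allylsilane; ring A closes last.
- Stereochemistry: the ring-A C–Br centre comes from catalytic enantioselective bromochlorination, and the carbinol from Cornforth addition to the α-bromo aldehyde. The ring-B centres come from Shi epoxidation, invertive bromide opening and retentive chloride substitution. The spiro centre comes from the Z alkene geometry (lithium-chelated enolate) relayed through a chair closure.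
- The ring-B halogens must precede the spiro closure: the target carries them trans-diequatorial, which anti addition to the finished spirocycle should not give.

Key step: step 13

Remark on the chemistry: in steps 1 and 8 the catalyst antipode is the one whose established sense of induction gives the descriptor stated for the product; compounds 1, 4, 7 and 11 are taken as commercial.

**Step 1**
Reactants: 1 3-methylbut-2-en-1-ol
Product: 2 (2R)-2-bromo-3-chloro-3-methylbutan-1-ol
Conditions: NBS, ClTi(OiPr)3 (1.1 equiv), chiral tridentate Schiff-base amino-diol ligand (20 mol %), hexanes, −20 °C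
Reagents that add atoms: N-bromosuccinimide O=C1CCC(=O)N1Br; chlorotitanium triisopropoxide CC(C)O[Ti](Cl)(OC(C)C)OC(C)C
Why: Titanium-mediated catalytic enantioselective bromochlorination of an allylic alcohol: the ligand-bound titanium alkoxide directs bromonium formation to one alkene face and chloride opens it anti at the tertiary carbon (Markovnikov), which should set the C–Br centre as R.

**Step 2**
Reactants: 2 (2R)-2-bromo-3-chloro-3-methylbutan-1-ol
Product: 3 (2R)-2-bromo-3-chloro-3-methylbutanal
Conditions: Dess–Martin periodinane, CH2Cl2, 0 °C → rt; used crude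
Reagents that add atoms: none
Why: Dess–Martin oxidation is neutral and fast, so the configurationally labile α-bromo aldehyde should form without epimerisation.

**Step 3**
Reactants: 3 (2R)-2-bromo-3-chloro-3-methylbutanal; 4 [(1-ethoxycyclopropyl)oxy]trimethylsilane
Product: 6 (5R)-5-[(1R)-1-bromo-2-chloro-2-methylpropyl]oxolan-2-one, via silyl ether 5 (not isolated)
Conditions: 4, ZnCl2, Et2O, rt; then 3, CH2Cl2, 0 °C → rt; then TsOH·H2O (cat.), CH2Cl2, rt
Reagents that add atoms: none
Why: Zinc homoenolate addition to an aldehyde accelerated by Me3SiCl (homo-Reformatsky reaction) followed by acid lactonisation; the carbinol centre should arise by Cornforth/polar Felkin–Anh attack anti to the C–Br bond, giving the 1,2-anti bromohydrin relationship (5R).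

**Step 4**
Reactants: 6 (5R)-5-[(1R)-1-bromo-2-chloro-2-methylpropyl]oxolan-2-one; 7 4-methylpent-4-enoic acid
Product: 9 (5R)-5-[(1R)-1-bromo-2-chloro-2-methylpropyl]-3-(4-methylpent-4-enoyl)oxolan-2-one, via acyl imidazole 8 (not isolated)
Conditions: 7, 1,1'-carbonyldiimidazole, THF, rt; 6, LiN(SiMe3)2 (2.2 equiv), THF, −78 °C, then 8, −78 → −20 °C; aq. NH4Cl
Reagents that add atoms: none
Why: Crossed Claisen-type C-acylation of a lactone lithium enolate by an N-acylimidazole; the second equivalent of base holds the β-keto lactone as its enolate, and the centre between the carbonyls does not matter because it becomes sp2 in step 5.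

**Step 5**
Reactants: 9 (5R)-5-[(1R)-1-bromo-2-chloro-2-methylpropyl]-3-(4-methylpent-4-enoyl)oxolan-2-one
Product: 10 (3Z,5R)-5-[(1R)-1-bromo-2-chloro-2-methylpropyl]-3-[4-methyl-1-(trifluoromethylsulfonyloxy)pent-4-enylidene]oxolan-2-one
Conditions: Tf2O, Et3N, LiOTf, CH2Cl2, −78 → 0 °C
Reagents that add atoms: trifluoromethanesulfonic anhydride O=S(=O)(OS(=O)(=O)C(F)(F)F)C(F)(F)F
Why: O-sulfonylation of a 1,3-dicarbonyl enolate under lithium chelation: Li+ holds the enolate oxygen syn to the lactone carbonyl, so the triflate should form as the Z isomer with the pentenyl chain cis to the ring CH2.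

**Step 6**
Reactants: 10 the Z enol triflate; 11 allyltributylstannane
Product: 12 (3Z,5R)-5-[(1R)-1-bromo-2-chloro-2-methylpropyl]-3-(7-methylocta-1,7-dien-4-ylidene)oxolan-2-one
Conditions: Pd(PPh3)4 (5 mol %), LiCl, THF, 60 °C
Reagents that add atoms: none
Why: Stille coupling of a vinyl triflate proceeds with retention at the sp2 carbon, so the allyl group should end cis to the lactone carbonyl; the hindered alkyl halides are not expected to add to zerovalent palladium under these conditions.

**Step 7**
Reactants: 12 the skipped triene lactone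
Product: 13 (3Z,5R)-5-[(1R)-1-bromo-2-chloro-2-methylpropyl]-3-(4-methylcyclohex-3-en-1-ylidene)oxolan-2-one
Conditions: second-generation Grubbs catalyst (5 mol %), CH2Cl2, 40 °C
Reagents that add atoms: none
Why: Ring-closing metathesis of the two terminal alkenes closes ring B as a trisubstituted cyclohexene; the conjugated tetrasubstituted alkene is inert and keeps its geometry.

**Step 8**
Reactants: 13 the ring-B cyclohexene lactone
Product: 14 (3Z,5R)-5-[(1R)-1-bromo-2-chloro-2-methylpropyl]-3-[(1R,6S)-6-methyl-7-oxabicyclo[4.1.0]heptan-3-ylidene]oxolan-2-one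
Conditions: D-fructose-derived Shi ketone (30 mol %), KHSO5 (Oxone), K2CO3, Bu4NHSO4 (cat.), MeCN/dimethoxymethane/aq. buffer (pH 10.5), 0 °C
Reagents that add atoms: potassium peroxymonosulfate [K+].[O-]S(=O)(=O)OO
Why: Shi epoxidation: the chiral dioxirane should attack only the electron-rich trisubstituted ring alkene (the conjugated alkene is deactivated), and the spiro transition-state model for trisubstituted alkenes predicts oxygen delivery to the face that gives the (1R,6S) epoxide.

**Step 9**
Reactants: 14 the ring-B epoxide
Product: 15 (3Z,5R)-3-[(3S,4S)-3-bromo-4-hydroxy-4-methylcyclohexylidene]-5-[(1R)-1-bromo-2-chloro-2-methylpropyl]oxolan-2-one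
Conditions: Li2NiBr4 (THF solution), 0 °C → rt; pH 7 buffer
Reagents that add atoms: dilithium tetrabromonickelate [Li+].[Li+].[Ni+2].[Br-].[Br-].[Br-].[Br-]
Why: SN2 opening of a trisubstituted epoxide by soft bromide at the secondary carbon with inversion (trans-diaxial opening) should set the ring-B C–Br centre and leave the tertiary C–O centre untouched.

**Step 10**
Reactants: 15 the ring-B bromohydrin
Product: 16 (3Z,5R)-3-[(3S,4S)-3-bromo-4-chloro-4-methylcyclohexylidene]-5-[(1R)-1-bromo-2-chloro-2-methylpropyl]oxolan-2-one
Conditions: HCl (4 M in 1,4-dioxane), CH2Cl2, 0 °C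
Reagents that add atoms: hydrogen chloride Cl
Why: Substitution of a tertiary β-bromo alcohol with neighbouring-group participation: ionisation gives the bridged bromonium ion, which chloride opens at the tertiary carbon anti to bromine, so the C–O bond is replaced with net retention and the trans bromochloride results.

**Step 11**
Reactants: 16 the bromochloride lactone
Product: 17 (2Z,4R,5R)-5-bromo-2-[(3S,4S)-3-bromo-4-chloro-4-methylcyclohexylidene]-6-chloro-6-methylheptane-1,4-diol
Conditions: iBu2AlH (4 equiv), CH2Cl2, −78 → −20 °C; aq. potassium sodium tartrate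
Reagents that add atoms: none
Why: Hydride reduction of the lactone to the 1,4-diol should leave the alkene geometry and the alkyl halides untouched at low temperature.

**Step 12**
Reactants: 17 the 1,4-diol
Product: 18 (3R,4R,6Z)-3-bromo-6-[(3S,4S)-3-bromo-4-chloro-4-methylcyclohexylidene]-2-chloro-2-methyl-7-(trimethylsilyl)heptan-4-ol
Conditions: Pd(BF4)2(MeCN)4 (5 mol %), Me3SiSiMe3, DMSO/MeOH (1:1), 50 °C
Reagents that add atoms: hexamethyldisilane C[Si](C)(C)[Si](C)(C)C
Why: Palladium-catalysed silylation of an allylic alcohol with a disilane through an allylpalladium intermediate puts silicon on the primary terminus, so the tetrasubstituted alkene and its Z geometry are kept; this reaction type runs in methanol without ether formation, so the secondary hydroxyl should be tolerated.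

**Step 13**
Reactants: 18 the allylsilane
Product: 20 (2S,3S,6S,9R,10S)-2,10-dibromo-3-chloro-3,11,11-trimethyl-7-methylidenespiro[5.5]undecan-9-ol, via bromonium chloride 19 (not isolated)
Conditions: (CF3)2CHOH, 2,6-di-tert-butyl-4-methylpyridine (1.5 equiv), 0 °C → rt
Reagents that add atoms: none
Why: HFIP ionises the tertiary C–Cl bond of the side chain with anchimeric assistance from the vicinal bromine to give the configurationally defined bromonium ion 19, the ring-B carbon of the allylsilane (its γ-carbon) opens this ion at the tertiary carbon anti to bromine, and the resulting β-silyl cation loses the Me3Si group to leave the exocyclic methylene. The closest known reaction types are the bromonium-initiated cation–olefin cyclisation started by solvolysis of an enantioenriched vicinal bromochloride and the allylsilane-terminated cation–olefin cyclisation. Ring A closes in the 6-endo-trig mode with respect to the nucleophilic alkene (the bromonium ring is opened exo) through a chair in which the C–Br bond is equatorial and the hydroxyl axial. The ring-A C–Br centre is not touched (substitution occurs at the neighbouring CMe2 carbon) and keeps the configuration from step 1, while the spiro centre is fixed by the Z alkene geometry: the ring-B CH2 next to CHBr is cis to CH2SiMe3 and so becomes equatorial on ring A, on the face of Br and OH, with ring B reacting through its diequatorial-dihalide conformer by equatorial attack. The step needs ionisation of the side-chain chloride without destructive loss of the ring-B chloride (ion-pair return should make the latter unproductive), C–C and not C–O bond formation (the hydroxyl could only form an oxetane), and desilylation and not proton loss (secured by silicon, with the hindered pyridine removing HCl so the allylsilane is not protodesilylated).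

**Compound list**

1 | 3-methylbut-2-en-1-ol (prenol) | CC(C)=CCO | starting material
2 | (2R)-2-bromo-3-chloro-3-methylbutan-1-ol | OC[C@@H](Br)C(C)(C)Cl | intermediate
3 | (2R)-2-bromo-3-chloro-3-methylbutanal | O=C[C@@H](Br)C(C)(C)Cl | intermediate
4 | [(1-ethoxycyclopropyl)oxy]trimethylsilane | CCOC1(CC1)O[Si](C)(C)C | starting material
5 | ethyl (4R,5R)-5-bromo-6-chloro-6-methyl-4-(trimethylsilyloxy)heptanoate | CCOC(=O)CC[C@@H](O[Si](C)(C)C)[C@@H](Br)C(C)(C)Cl | intermediate
6 | (5R)-5-[(1R)-1-bromo-2-chloro-2-methylpropyl]oxolan-2-one | O=C1O[C@@H]([C@@H](Br)C(C)(C)Cl)CC1 | intermediate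
7 | 4-methylpent-4-enoic acid | CC(=C)CCC(=O)O | starting material
8 | 1-(imidazol-1-yl)-4-methylpent-4-en-1-one | CC(=C)CCC(=O)n1ccnc1 | intermediate
9 | (5R)-5-[(1R)-1-bromo-2-chloro-2-methylpropyl]-3-(4-methylpent-4-enoyl)oxolan-2-one (C3 epimers, largely enol) | O=C1O[C@@H]([C@@H](Br)C(C)(C)Cl)CC1C(=O)CCC(C)=C | intermediate
10 | (3Z,5R)-5-[(1R)-1-bromo-2-chloro-2-methylpropyl]-3-[4-methyl-1-(trifluoromethylsulfonyloxy)pent-4-enylidene]oxolan-2-one | O=C1O[C@@H]([C@@H](Br)C(C)(C)Cl)C/C1=C(\CCC(C)=C)OS(=O)(=O)C(F)(F)F | intermediate
11 | allyltributylstannane | C=CC[Sn](CCCC)(CCCC)CCCC | starting material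
12 | (3Z,5R)-5-[(1R)-1-bromo-2-chloro-2-methylpropyl]-3-(7-methylocta-1,7-dien-4-ylidene)oxolan-2-one | O=C1O[C@@H]([C@@H](Br)C(C)(C)Cl)C/C1=C(\CCC(C)=C)CC=C | intermediate
13 | (3Z,5R)-5-[(1R)-1-bromo-2-chloro-2-methylpropyl]-3-(4-methylcyclohex-3-en-1-ylidene)oxolan-2-one | O=C1O[C@@H]([C@@H](Br)C(C)(C)Cl)C/C1=C2\CCC(C)=CC2 | intermediate
14 | (3Z,5R)-5-[(1R)-1-bromo-2-chloro-2-methylpropyl]-3-[(1R,6S)-6-methyl-7-oxabicyclo[4.1.0]heptan-3-ylidene]oxolan-2-one | O=C1O[C@@H]([C@@H](Br)C(C)(C)Cl)C/C1=C2\CC[C@]3(C)O[C@@H]3C2 | intermediate
15 | (3Z,5R)-3-[(3S,4S)-3-bromo-4-hydroxy-4-methylcyclohexylidene]-5-[(1R)-1-bromo-2-chloro-2-methylpropyl]oxolan-2-one | O=C1O[C@@H]([C@@H](Br)C(C)(C)Cl)C/C1=C2\CC[C@](C)(O)[C@@H](Br)C2 | intermediate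
16 | (3Z,5R)-3-[(3S,4S)-3-bromo-4-chloro-4-methylcyclohexylidene]-5-[(1R)-1-bromo-2-chloro-2-methylpropyl]oxolan-2-one | O=C1O[C@@H]([C@@H](Br)C(C)(C)Cl)C/C1=C2\CC[C@](C)(Cl)[C@@H](Br)C2 | intermediate
17 | (2Z,4R,5R)-5-bromo-2-[(3S,4S)-3-bromo-4-chloro-4-methylcyclohexylidene]-6-chloro-6-methylheptane-1,4-diol | OC/C(C[C@@H](O)[C@@H](Br)C(C)(C)Cl)=C1/CC[C@](C)(Cl)[C@@H](Br)C1 | intermediate
18 | (3R,4R,6Z)-3-bromo-6-[(3S,4S)-3-bromo-4-chloro-4-methylcyclohexylidene]-2-chloro-2-methyl-7-(trimethylsilyl)heptan-4-ol | C[Si](C)(C)C/C(C[C@@H](O)[C@@H](Br)C(C)(C)Cl)=C1/CC[C@](C)(Cl)[C@@H](Br)C1 | intermediate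
19 | bromonium chloride formed from 18 (bromine bridging the CH and CMe2 carbons of the side chain) | C[Si](C)(C)C/C(C[C@@H](O)[C@H]1[Br+]C1(C)C)=C2/CC[C@](C)(Cl)[C@@H](Br)C2.[Cl-] | intermediate
20 | (2S,3S,6S,9R,10S)-2,10-dibromo-3-chloro-3,11,11-trimethyl-7-methylidenespiro[5.5]undecan-9-ol | C=C1C[C@@H](O)[C@@H](Br)C(C)(C)[C@]12CC[C@](C)(Cl)[C@@H](Br)C2 | target

**Count and risks**

Total step count: 13. Longest linear sequence: 13 steps (from 1).

Steps most likely to fail:

Step 13. The silyl group may be lost by protodesilylation before the side-chain chloride ionises, or the ring-B chloride may ionise and eliminate during a slow closure. The fallback ends the cyclisation by proton loss instead of by silicon. It sets out from 17: the primary allylic hydroxyl is mesylated selectively (MsCl, 2,4,6-collidine, CH2Cl2, −40 °C) to (2Z,4R,5R)-5-bromo-2-[(3S,4S)-3-bromo-4-chloro-4-methylcyclohexylidene]-6-chloro-4-hydroxy-6-methylheptyl methanesulfonate F1. This is displaced by hydride in the same flask (LiBHEt3, THF, −78 °C) to (3R,4R,6E)-3-bromo-6-[(3S,4S)-3-bromo-4-chloro-4-methylcyclohexylidene]-2-chloro-2-methylheptan-4-ol F2. F2 is closed in HFIP with the hindered pyridine as in step 13, the cation now losing a proton from the methyl group, and the route is rejoined at 20.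

Step 12. The free secondary hydroxyl may attack the allylpalladium intermediate to form a tetrahydrofuran, or the tertiary chlorides may solvolyse in warm methanol. The fallback is a protecting-group relay from 17. Both hydroxyls are silylated (Et3SiCl, imidazole, CH2Cl2) to the bis(triethylsilyl) ether of 17 F3. The primary silyl ether is cleaved selectively (pyridinium p-toluenesulfonate, MeOH, 0 °C) to the 4-O-triethylsilyl ether of 17 F4. F4 is acetylated and silylated in an aprotic medium (Ac2O, pyridine; then Me3SiSiMe3, Pd(dba)2, LiCl, DMF) to the triethylsilyl ether of 18 F5. The secondary silyl group is removed with mild acid (AcOH/THF/H2O) and the route is rejoined at 18.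

Step 8. Facial selectivity may be poor, because the ring alkene is remote from every stereocentre and only the catalyst tells its faces apart. The fallback drops the epoxide detour and sets out from 13: direct anti bromochlorination of the ring alkene (Bu4NBrCl2, CH2Cl2, −78 °C; bromine to the secondary, chlorine to the tertiary carbon) gives 16 together with its ring-B diastereomer (3Z,5R)-3-[(3R,4R)-3-bromo-4-chloro-4-methylcyclohexylidene]-5-[(1R)-1-bromo-2-chloro-2-methylpropyl]oxolan-2-one F6. The two diastereomers are separated by preparative chromatography and the route is rejoined at 16.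

**Further compounds**

F1 | step 13 | (2Z,4R,5R)-5-bromo-2-[(3S,4S)-3-bromo-4-chloro-4-methylcyclohexylidene]-6-chloro-4-hydroxy-6-methylheptyl methanesulfonate | CS(=O)(=O)OC/C(C[C@@H](O)[C@@H](Br)C(C)(C)Cl)=C1/CC[C@](C)(Cl)[C@@H](Br)C1
F2 | step 13 | (3R,4R,6E)-3-bromo-6-[(3S,4S)-3-bromo-4-chloro-4-methylcyclohexylidene]-2-chloro-2-methylheptan-4-ol | C/C(C[C@@H](O)[C@@H](Br)C(C)(C)Cl)=C1/CC[C@](C)(Cl)[C@@H](Br)C1
F3 | step 12 | bis(triethylsilyl) ether of 17 | CC[Si](CC)(CC)OC/C(C[C@@H](O[Si](CC)(CC)CC)[C@@H](Br)C(C)(C)Cl)=C1/CC[C@](C)(Cl)[C@@H](Br)C1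
F4 | step 12 | 4-O-triethylsilyl ether of 17 | OC/C(C[C@@H](O[Si](CC)(CC)CC)[C@@H](Br)C(C)(C)Cl)=C1/CC[C@](C)(Cl)[C@@H](Br)C1
F5 | step 12 | triethylsilyl ether of 18 | C[Si](C)(C)C/C(C[C@@H](O[Si](CC)(CC)CC)[C@@H](Br)C(C)(C)Cl)=C1/CC[C@](C)(Cl)[C@@H](Br)C1
F6 | step 8 | (3Z,5R)-3-[(3R,4R)-3-bromo-4-chloro-4-methylcyclohexylidene]-5-[(1R)-1-bromo-2-chloro-2-methylpropyl]oxolan-2-one | O=C1O[C@@H]([C@@H](Br)C(C)(C)Cl)C/C1=C2\CC[C@@](C)(Cl)[C@H](Br)C2
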